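**Plan**

- Retrosynthesis: the two ester C–O bonds are cut first, giving the benzyl-protected mixed α-truxillic acid 27 and two molecules of amino alcohol 16. In 16 the C1–C7a bond is cut (back to enone 13), then C7=C7a (ring-closing metathesis) and C4a–C5 (Johnson–Claisen). In 27 the two aryl–cyclobutane bonds are cut.
- Enabling feature: in the octahydrocyclopenta[c]pyridine, C1 is a CH2 between N2 and the ring-fusion carbon C7a, and C7a is β to the C6 carbonyl across the methyl-bearing C7. An N–CH2 radical can therefore close the piperidine ring onto a C7=C7a cyclopentenone.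
- Forward order: acyclic chain (steps 1–6), cyclopentenone by metathesis (step 7), amine (step 9), piperidine ring by radical closure (step 10), carbinol (step 11). Separately the cyclobutane is arylated twice (steps 12–17). A double Mitsunobu esterification and debenzylation finish the route (steps 18–19).
- Stereochemistry: C4 comes from the (S)-Roche ester and C4a from chirality transfer in the Claisen step out of a CBS-derived carbinol. C7a follows from C4a (cis fusion), C7 from equilibration, C6 from hydride reduction followed by Mitsunobu inversion.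
- Cyclobutane: the relative configuration comes from two amide-directed cis C–H arylations separated by one epimerisation, the absolute configuration from resolution of 21.

Key step: step 10

Remark: locants C1–C7a follow cyclopenta[c]pyridine numbering; "α-truxillic configuration" means aryl groups mutually trans, carboxyl groups mutually trans, and the C1 carboxyl cis to the C2 aryl group. The C–H arylation of step 13 necessarily gives a racemate, which is resolved in that step, so every later cyclobutane is a single enantiomer.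

**Route**

Step 1
Reactants: 1 methyl (2S)-3-hydroxy-2-methylpropanoate
Product: 2 methyl (2S)-3-[(tert-butyldimethylsilyl)oxy]-2-methylpropanoate
Conditions: TBSCl, imidazole, DMF, 0 °C → rt
Reagents that add atoms: tert-butyldimethylsilyl chloride, CC(C)(C)[Si](C)(C)Cl
Why: Imidazole-promoted silylation of the primary alcohol, in which the stereocentre takes no part.

Step 2
Reactants: 2 methyl (2S)-3-[(tert-butyldimethylsilyl)oxy]-2-methylpropanoate
Product: 3 (2S)-3-[(tert-butyldimethylsilyl)oxy]-2-methylpropanal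
Conditions: DIBAL-H (1.05 equiv), CH2Cl2, −78 °C; Rochelle salt
Reagents that add atoms: none
Why: DIBAL-H half-reduction of the ester proceeds through a tetrahedral aluminate that is stable at −78 °C, so the aldehyde is released only on work-up and the α-stereocentre is kept.

Step 3
Reactants: 3 (2S)-3-[(tert-butyldimethylsilyl)oxy]-2-methylpropanal
Product: 4 (3E,5R)-6-[(tert-butyldimethylsilyl)oxy]-5-methylhex-3-en-2-one
Conditions: Ph3P=CHC(O)CH3, CH2Cl2, rt → 40 °C
Reagents that add atoms: 1-(triphenyl-λ5-phosphanylidene)propan-2-one, CC(=O)C=P(c1ccccc1)(c1ccccc1)c1ccccc1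
Why: Wittig olefination with a stabilised ylide should give the (E)-enone under neutral conditions that do not enolise the α-branched aldehyde.

Step 4
Reactants: 4 (3E,5R)-6-[(tert-butyldimethylsilyl)oxy]-5-methylhex-3-en-2-one
Product: 5 (2R,3E,5R)-6-[(tert-butyldimethylsilyl)oxy]-5-methylhex-3-en-2-ol
Conditions: (S)-Me-CBS (0.2 equiv), catecholborane, toluene, −78 °C
Reagents that add atoms: none
Why: Corey–Bakshi–Shibata reduction, in which the (S)-oxazaborolidine treats the alkenyl group as the large substituent and should give the (2R)-carbinol by catalyst control, with catecholborane at low temperature ensuring 1,2-reduction.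

Step 5
Reactants: 5 (2R,3E,5R)-6-[(tert-butyldimethylsilyl)oxy]-5-methylhex-3-en-2-ol
Product: 6 ethyl (3R,4E)-3-[(2R)-1-[(tert-butyldimethylsilyl)oxy]propan-2-yl]hex-4-enoate
Conditions: MeC(OEt)3, EtCO2H (cat.), 135 °C, removal of EtOH
Reagents that add atoms: triethyl orthoacetate, CCOC(C)(OCC)OCC
Why: Johnson–Claisen rearrangement through a chair transition state with the carbinol methyl equatorial should transfer the C2 configuration suprafacially to the new C3 centre (the future C4a, R) and form the (E)-propenyl group, the neighbouring C-methyl centre being a spectator.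

Step 6
Reactants: 6 ethyl (3R,4E)-3-[(2R)-1-[(tert-butyldimethylsilyl)oxy]propan-2-yl]hex-4-enoate
Product: 8 (5R,6E)-2-methyl-5-[(2R)-1-[(tert-butyldimethylsilyl)oxy]propan-2-yl]octa-1,6-dien-3-one, via Weinreb amide 7 (not isolated)
Conditions: MeNH(OMe)·HCl, i-PrMgCl, THF, −20 °C; then isopropenylMgBr, −20 → 0 °C; cold aq. NH4Cl
Reagents that add atoms: N,O-dimethylhydroxylamine hydrochloride, CNOC.Cl (in intermediate 7 only); isopropenylmagnesium bromide, CC(=C)[Mg]Br
Why: One-pot Weinreb ketone synthesis, in which the magnesium amide turns the ester into the N-methoxy-N-methylamide and its chelated adduct with the vinyl Grignard reagent collapses only on quench, which prevents over-addition.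

Step 7
Reactants: 8 (5R,6E)-2-methyl-5-[(2R)-1-[(tert-butyldimethylsilyl)oxy]propan-2-yl]octa-1,6-dien-3-one
Product: 9 (4R)-4-[(2R)-1-[(tert-butyldimethylsilyl)oxy]propan-2-yl]-2-methylcyclopent-2-en-1-one
Conditions: Grubbs II (5 mol %), CH2Cl2, 40 °C
Reagents that add atoms: none
Why: Ring-closing olefin metathesis of the 1,6-diene should form the trisubstituted cyclopentenone with loss of propene under neutral conditions that cannot epimerise the allylic stereocentre.

Step 8
Reactants: 9 (4R)-4-[(2R)-1-[(tert-butyldimethylsilyl)oxy]propan-2-yl]-2-methylcyclopent-2-en-1-one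
Product: 10 (4R)-4-[(2R)-1-hydroxypropan-2-yl]-2-methylcyclopent-2-en-1-one
Conditions: HF·pyridine, THF, 0 °C → rt
Reagents that add atoms: none
Why: Fluoride-mediated desilylation under buffered acidic conditions, preferred to basic fluoride so that the freed alcohol does not add to the enone.

Step 9
Reactants: 10 (4R)-4-[(2R)-1-hydroxypropan-2-yl]-2-methylcyclopent-2-en-1-one; 11 N-methyl-1-(trimethylsilyl)methanamine (2.5 equiv)
Product: 13 (4R)-2-methyl-4-[(2R)-1-{methyl[(trimethylsilyl)methyl]amino}propan-2-yl]cyclopent-2-en-1-one, via primary triflate 12 (not isolated)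
Conditions: Tf2O, 2,6-lutidine, CH2Cl2, −78 °C; then 11, −78 → 0 °C
Reagents that add atoms: trifluoromethanesulfonic anhydride, O=S(=O)(OS(=O)(=O)C(F)(F)F)C(F)(F)F (in intermediate 12 only)
Why: The primary triflate formed at −78 °C should undergo SN2 displacement by the secondary amine below 0 °C, faster than conjugate addition to the α-methyl enone, giving the tertiary α-silylamine without touching either stereocentre.

Step 10
Reactants: 13 (4R)-2-methyl-4-[(2R)-1-{methyl[(trimethylsilyl)methyl]amino}propan-2-yl]cyclopent-2-en-1-one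
Product: 15 (4R,4aS,7S,7aR)-2,4,7-trimethyloctahydro-6H-cyclopenta[c]pyridin-6-one, via C7-epimeric ketone 14 (not isolated)
Conditions: [Ir(ppy)2(dtbbpy)]PF6 (1 mol %), degassed MeOH (0.02 M), blue LEDs (450 nm), rt; then DBU (0.2 equiv), rt
Reagents that add atoms: none
Why: The excited iridium(III) complex oxidises the α-silylamine to its aminium radical cation, methanol-assisted loss of the silyl group gives the nucleophilic N–CH2 radical at C1, this adds to the enone β-carbon C7a, and the α-keto radical at C7 is reduced by Ir(II) to the enolate and protonated, which closes the catalytic cycle. The closest known reaction type is the photoinduced electron-transfer cyclisation of α-silylamines onto tethered enones (α-aminoalkyl radical conjugate addition). The piperidine ring closes in the 6-exo-trig mode. C7a is controlled by C4a, because the four-atom tether hangs from C4a and the new C1–C7a bond can form only on that face, so the ring fusion is cis. C7 is set by enolate protonation and then by DBU equilibration, which should place the methyl group trans to C1 on the convex face (14 → 15). The step needs radical formation at the silylated carbon only and no further oxidation of the product, and the C–Si bond secures both, since it fragments faster than α-deprotonation at N–CH3 or C3 and lowers the oxidation potential of 13 below that of the desilylated product amine.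

Step 11
Reactants: 15 (4R,4aS,7S,7aR)-2,4,7-trimethyloctahydro-6H-cyclopenta[c]pyridin-6-one
Product: 16 (4R,4aS,6S,7S,7aR)-2,4,7-trimethyloctahydro-1H-cyclopenta[c]pyridin-6-ol
Conditions: NaBH4, MeOH, −20 → 0 °C
Reagents that add atoms: none
Why: Borohydride reduction in which hydride should arrive from the convex face (the concave face is screened by C1 and C4 of the piperidine ring), giving the (6S)-alcohol with OH trans to the C7 methyl, that is, the C6 epimer of the configuration needed in the ester.

Step 12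
Reactants: 17 cis-3-(methoxycarbonyl)cyclobutane-1-carboxylic acid; 18 2-(methylsulfanyl)aniline
Product: 19 methyl cis-3-{[2-(methylsulfanyl)phenyl]carbamoyl}cyclobutane-1-carboxylate
Conditions: EDC·HCl, DMAP (cat.), CH2Cl2, rt
Reagents that add atoms: none
Why: Carbodiimide amide coupling installs the N,S-bidentate anilide that will direct the C–H activations.

Step 13
Reactants: 19 methyl cis-3-{[2-(methylsulfanyl)phenyl]carbamoyl}cyclobutane-1-carboxylate; 20 1-(benzyloxy)-4-iodobenzene
Product: 21 methyl (1S,2R,3R)-2-[4-(benzyloxy)phenyl]-3-{[2-(methylsulfanyl)phenyl]carbamoyl}cyclobutane-1-carboxylate (all-cis)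
Conditions: Pd(OAc)2 (15 mol %), Ag2CO3, PivOH, HFIP, 90 °C; then preparative chiral SFC
Reagents that add atoms: none
Why: Amide-directed Pd(II)/Pd(IV) C(sp3)–H arylation through a cis-fused five-membered palladacycle places the aryl group cis to the amide (all-cis product) at one of two enantiotopic CH2 groups, so the racemate that forms is resolved by chiral chromatography and the (1S,2R,3R) antipode is carried on.

Step 14
Reactants: 21 methyl (1S,2R,3R)-2-[4-(benzyloxy)phenyl]-3-{[2-(methylsulfanyl)phenyl]carbamoyl}cyclobutane-1-carboxylate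
Product: 22 methyl (1S,2R,3S)-2-[4-(benzyloxy)phenyl]-3-{[2-(methylsulfanyl)phenyl]carbamoyl}cyclobutane-1-carboxylate
Conditions: t-BuOLi, toluene, 50 °C; then aq. HCl
Reagents that add atoms: none
Why: Base-mediated epimerisation α to the amide moves the carboxamide trans to the aryl group and relieves the all-cis strain, lithium tert-butoxide in a non-polar solvent being the type of conditions known to invert this centre in closely related 2-arylcyclobutane ester amides while leaving the ester-bearing carbon alone.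

Step 15
Reactants: 23 4-iodo-2-methoxyphenol
Product: 24 1-(benzyloxy)-4-iodo-2-methoxybenzene
Conditions: BnBr, K2CO3, DMF, rt
Reagents that add atoms: benzyl bromide, BrCc1ccccc1
Why: Williamson etherification of the phenol.

Step 16
Reactants: 22 methyl (1S,2R,3S)-2-[4-(benzyloxy)phenyl]-3-{[2-(methylsulfanyl)phenyl]carbamoyl}cyclobutane-1-carboxylate; 24 1-(benzyloxy)-4-iodo-2-methoxybenzene
Product: 25 methyl (1R,2R,3R,4R)-2-[4-(benzyloxy)-3-methoxyphenyl]-4-[4-(benzyloxy)phenyl]-3-{[2-(methylsulfanyl)phenyl]carbamoyl}cyclobutane-1-carboxylate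
Conditions: Pd(OAc)2 (15 mol %), Ag2CO3, PivOH, HFIP, 90 °C
Reagents that add atoms: none
Why: Second amide-directed C–H arylation, in which the palladacycle again forms cis to the amide, now on the face opposite the first aryl group, so the new aryl should enter trans to the first aryl and to the ester and complete the head-to-tail α-truxillate pattern.

Step 17
Reactants: 25 methyl (1R,2R,3R,4R)-2-[4-(benzyloxy)-3-methoxyphenyl]-4-[4-(benzyloxy)phenyl]-3-{[2-(methylsulfanyl)phenyl]carbamoyl}cyclobutane-1-carboxylate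
Product: 27 (1R,3R)-2-[4-(benzyloxy)-3-methoxyphenyl]-4-[4-(benzyloxy)phenyl]cyclobutane-1,3-dicarboxylic acid of α-truxillic configuration, via N-Boc imide 26 (not isolated)
Conditions: Boc2O, DMAP, MeCN, rt; then LiOH, H2O2, THF/H2O, 0 °C → rt; 1 M HCl
Reagents that add atoms: di-tert-butyl dicarbonate, CC(C)(C)OC(=O)OC(=O)OC(C)(C)C (in intermediate 26 only); water (as LiOH/H2O2), O
Why: N-Boc activation twists the anilide out of conjugation so that lithium hydroperoxide should cleave it at 0 °C while the same medium saponifies the methyl ester, conditions mild enough to keep both α-stereocentres.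

Step 18
Reactants: 27 (1R,3R)-2-[4-(benzyloxy)-3-methoxyphenyl]-4-[4-(benzyloxy)phenyl]cyclobutane-1,3-dicarboxylic acid; 16 (4R,4aS,6S,7S,7aR)-2,4,7-trimethyloctahydro-1H-cyclopenta[c]pyridin-6-ol (2.3 equiv)
Product: 28 bis[(4R,4aS,6R,7S,7aR)-2,4,7-trimethyloctahydro-1H-cyclopenta[c]pyridin-6-yl] (1R,3R)-2-[4-(benzyloxy)-3-methoxyphenyl]-4-[4-(benzyloxy)phenyl]cyclobutane-1,3-dicarboxylate
Conditions: PPh3, DIAD, THF, 0 °C → rt
Reagents that add atoms: none
Why: Mitsunobu esterification, in which each carboxylate should displace the oxyphosphonium group of 16 from the convex face with inversion, turning (6S) into the (6R)-esters without affecting the cyclobutane centres.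

Step 19
Reactants: 28 bis[(4R,4aS,6R,7S,7aR)-2,4,7-trimethyloctahydro-1H-cyclopenta[c]pyridin-6-yl] (1R,3R)-2-[4-(benzyloxy)-3-methoxyphenyl]-4-[4-(benzyloxy)phenyl]cyclobutane-1,3-dicarboxylate
Product: 29 bis[(4R,4aS,6R,7S,7aR)-2,4,7-trimethyloctahydro-1H-cyclopenta[c]pyridin-6-yl] (1R,3R)-2-(4-hydroxy-3-methoxyphenyl)-4-(4-hydroxyphenyl)cyclobutane-1,3-dicarboxylate
Conditions: H2 (1 atm), Pd/C, EtOAc/MeOH, rt
Reagents that add atoms: none
Why: Hydrogenolysis of the two aryl benzyl ethers over palladium should leave the esters, the tertiary amines and the cyclobutane untouched.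

**Compound list**

1 | methyl (2S)-3-hydroxy-2-methylpropanoate | COC(=O)[C@@H](C)CO | starting material
2 | methyl (2S)-3-[(tert-butyldimethylsilyl)oxy]-2-methylpropanoate | COC(=O)[C@@H](C)CO[Si](C)(C)C(C)(C)C | intermediate
3 | (2S)-3-[(tert-butyldimethylsilyl)oxy]-2-methylpropanal | O=C[C@@H](C)CO[Si](C)(C)C(C)(C)C | intermediate
4 | (3E,5R)-6-[(tert-butyldimethylsilyl)oxy]-5-methylhex-3-en-2-one | CC(=O)/C=C/[C@@H](C)CO[Si](C)(C)C(C)(C)C | intermediate
5 | (2R,3E,5R)-6-[(tert-butyldimethylsilyl)oxy]-5-methylhex-3-en-2-ol | C[C@@H](O)/C=C/[C@@H](C)CO[Si](C)(C)C(C)(C)C | intermediate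
6 | ethyl (3R,4E)-3-[(2R)-1-[(tert-butyldimethylsilyl)oxy]propan-2-yl]hex-4-enoate | CCOC(=O)C[C@H](/C=C/C)[C@@H](C)CO[Si](C)(C)C(C)(C)C | intermediate
7 | (3R,4E)-N-methoxy-N-methyl-3-[(2R)-1-[(tert-butyldimethylsilyl)oxy]propan-2-yl]hex-4-enamide | CON(C)C(=O)C[C@H](/C=C/C)[C@@H](C)CO[Si](C)(C)C(C)(C)C | intermediate
8 | (5R,6E)-2-methyl-5-[(2R)-1-[(tert-butyldimethylsilyl)oxy]propan-2-yl]octa-1,6-dien-3-one | C=C(C)C(=O)C[C@H](/C=C/C)[C@@H](C)CO[Si](C)(C)C(C)(C)C | intermediate
9 | (4R)-4-[(2R)-1-[(tert-butyldimethylsilyl)oxy]propan-2-yl]-2-methylcyclopent-2-en-1-one | O=C1C[C@@H]([C@@H](C)CO[Si](C)(C)C(C)(C)C)C=C1C | intermediate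
10 | (4R)-4-[(2R)-1-hydroxypropan-2-yl]-2-methylcyclopent-2-en-1-one | O=C1C[C@@H]([C@@H](C)CO)C=C1C | intermediate
11 | N-methyl-1-(trimethylsilyl)methanamine | CNC[Si](C)(C)C | starting material
12 | (2R)-2-[(1R)-3-methyl-4-oxocyclopent-2-en-1-yl]propyl trifluoromethanesulfonate | O=C1C[C@@H]([C@@H](C)COS(=O)(=O)C(F)(F)F)C=C1C | intermediate
13 | (4R)-2-methyl-4-[(2R)-1-{methyl[(trimethylsilyl)methyl]amino}propan-2-yl]cyclopent-2-en-1-one | O=C1C[C@@H]([C@@H](C)CN(C)C[Si](C)(C)C)C=C1C | intermediate
14 | (4R,4aS,7R,7aR)-2,4,7-trimethyloctahydro-6H-cyclopenta[c]pyridin-6-one | O=C1C[C@@H]2[C@@H](CN(C)C[C@@H]2C)[C@H]1C | intermediate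
15 | (4R,4aS,7S,7aR)-2,4,7-trimethyloctahydro-6H-cyclopenta[c]pyridin-6-one | O=C1C[C@@H]2[C@@H](CN(C)C[C@@H]2C)[C@@H]1C | intermediate
16 | (4R,4aS,6S,7S,7aR)-2,4,7-trimethyloctahydro-1H-cyclopenta[c]pyridin-6-ol | O[C@H]1C[C@@H]2[C@@H](CN(C)C[C@@H]2C)[C@@H]1C | intermediate
17 | cis-3-(methoxycarbonyl)cyclobutane-1-carboxylic acid | OC(=O)[C@H]1C[C@@H](C(=O)OC)C1 | starting material
18 | 2-(methylsulfanyl)aniline | CSc1ccccc1N | starting material
19 | methyl cis-3-{[2-(methylsulfanyl)phenyl]carbamoyl}cyclobutane-1-carboxylate | CSc1ccccc1NC(=O)[C@H]1C[C@@H](C(=O)OC)C1 | intermediate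
20 | 1-(benzyloxy)-4-iodobenzene | Ic1ccc(OCc2ccccc2)cc1 | starting material
21 | methyl (1S,2R,3R)-2-[4-(benzyloxy)phenyl]-3-{[2-(methylsulfanyl)phenyl]carbamoyl}cyclobutane-1-carboxylate (ester, aryl and amide all cis) | C1[C@H](C(=O)OC)[C@H](c2ccc(OCc3ccccc3)cc2)[C@@H]1C(=O)Nc1ccccc1SC | intermediate
22 | methyl (1S,2R,3S)-2-[4-(benzyloxy)phenyl]-3-{[2-(methylsulfanyl)phenyl]carbamoyl}cyclobutane-1-carboxylate (ester cis, amide trans to the aryl) | C1[C@H](C(=O)OC)[C@H](c2ccc(OCc3ccccc3)cc2)[C@H]1C(=O)Nc1ccccc1SC | intermediate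
23 | 4-iodo-2-methoxyphenol | COc1cc(I)ccc1O | starting material
24 | 1-(benzyloxy)-4-iodo-2-methoxybenzene | COc1cc(I)ccc1OCc1ccccc1 | intermediate
25 | methyl (1R,2R,3R,4R)-2-[4-(benzyloxy)-3-methoxyphenyl]-4-[4-(benzyloxy)phenyl]-3-{[2-(methylsulfanyl)phenyl]carbamoyl}cyclobutane-1-carboxylate (aryls trans; ester cis to the 4-aryl, amide cis to the 2-aryl) | COc1cc([C@H]2[C@H](C(=O)OC)[C@H](c3ccc(OCc4ccccc4)cc3)[C@H]2C(=O)Nc2ccccc2SC)ccc1OCc1ccccc1 | intermediate
26 | methyl (1R,2R,3R,4R)-2-[4-(benzyloxy)-3-methoxyphenyl]-4-[4-(benzyloxy)phenyl]-3-{(tert-butoxycarbonyl)[2-(methylsulfanyl)phenyl]carbamoyl}cyclobutane-1-carboxylate | COc1cc([C@H]2[C@H](C(=O)OC)[C@H](c3ccc(OCc4ccccc4)cc3)[C@H]2C(=O)N(C(=O)OC(C)(C)C)c2ccccc2SC)ccc1OCc1ccccc1 | intermediate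
27 | (1R,3R)-2-[4-(benzyloxy)-3-methoxyphenyl]-4-[4-(benzyloxy)phenyl]cyclobutane-1,3-dicarboxylic acid, α-truxillic configuration | COc1cc([C@H]2[C@H](C(=O)O)[C@H](c3ccc(OCc4ccccc4)cc3)[C@H]2C(=O)O)ccc1OCc1ccccc1 | intermediate
28 | bis[(4R,4aS,6R,7S,7aR)-2,4,7-trimethyloctahydro-1H-cyclopenta[c]pyridin-6-yl] (1R,3R)-2-[4-(benzyloxy)-3-methoxyphenyl]-4-[4-(benzyloxy)phenyl]cyclobutane-1,3-dicarboxylate, α-truxillate configuration | COc1cc([C@H]2[C@H](C(=O)O[C@@H]3C[C@@H]4[C@@H](CN(C)C[C@@H]4C)[C@@H]3C)[C@H](c3ccc(OCc4ccccc4)cc3)[C@H]2C(=O)O[C@@H]2C[C@@H]3[C@@H](CN(C)C[C@@H]3C)[C@@H]2C)ccc1OCc1ccccc1 | intermediate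
29 | bis[(4R,4aS,6R,7S,7aR)-2,4,7-trimethyloctahydro-1H-cyclopenta[c]pyridin-6-yl] (1R,3R)-2-(4-hydroxy-3-methoxyphenyl)-4-(4-hydroxyphenyl)cyclobutane-1,3-dicarboxylate, α-truxillate configuration (CNP0331906.2) | COc1cc([C@H]2[C@H](C(=O)O[C@@H]3C[C@@H]4[C@@H](CN(C)C[C@@H]4C)[C@@H]3C)[C@H](c3ccc(O)cc3)[C@H]2C(=O)O[C@@H]2C[C@@H]3[C@@H](CN(C)C[C@@H]3C)[C@@H]2C)ccc1O | target

**Totals**

Total step count: 19. Longest linear sequence: 13 steps (steps 1–11, 18 and 19).

**Steps most likely to fail**

Step 10. Back electron transfer may outrun desilylation of the aminium radical cation, or the product amine may be oxidised in competition with 13, so that conversion stalls or the product is degraded. The fallback generates the same C1 radical by decarboxylation. It sets out from alcohol 10, which is triflated as in step 9. The triflate 12 is treated with sarcosine tert-butyl ester to give tert-butyl N-methyl-N-{(2R)-2-[(1R)-3-methyl-4-oxocyclopent-2-en-1-yl]propyl}glycinate F1. Trifluoroacetic acid then frees N-methyl-N-{(2R)-2-[(1R)-3-methyl-4-oxocyclopent-2-en-1-yl]propyl}glycine F2. Irradiation of F2 with Ir[dF(CF3)ppy]2(dtbbpy)PF6 and K2HPO4 in DMF (blue LEDs) should oxidise the carboxylate, expel CO2 and close the same ring. After the DBU equilibration the route is rejoined at ketone 15.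

Step 14. Site selectivity of the epimerisation may be lost, the ester-bearing carbon inverting as well as, or instead of, the amide-bearing one. The fallback gives up kinetic selectivity and uses thermodynamic control. It sets out from 21, which is equilibrated at both carbonyl-bearing carbons (NaOMe, MeOH, reflux) to methyl (1R,2R,3S)-2-[4-(benzyloxy)phenyl]-3-{[2-(methylsulfanyl)phenyl]carbamoyl}cyclobutane-1-carboxylate F3, the isomer with both carbonyl groups trans to the aryl group. Arylation of F3 with 24 under the conditions of step 16 should give methyl (1S,2R,3R,4R)-2-[4-(benzyloxy)-3-methoxyphenyl]-4-[4-(benzyloxy)phenyl]-3-{[2-(methylsulfanyl)phenyl]carbamoyl}cyclobutane-1-carboxylate F4, in which the new aryl group is flanked by two cis carbonyl groups. Mild base (DBU, toluene) should then invert only the more acidic ester-bearing carbon and relieve that crowding, and the route is rejoined at 25.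

Step 18. The second esterification may remain incomplete, or the activated hindered carbinol may undergo E2 elimination instead of substitution. The fallback replaces the redox condensation by a carboxylate SN2 displacement and sets out from 16 and 27. Alcohol 16 is converted with MsCl and Et3N into (4R,4aS,6S,7S,7aR)-2,4,7-trimethyloctahydro-1H-cyclopenta[c]pyridin-6-yl methanesulfonate F5. Diacid 27 is converted with Cs2CO3 in DMF into dicaesium (1R,3R)-2-[4-(benzyloxy)-3-methoxyphenyl]-4-[4-(benzyloxy)phenyl]cyclobutane-1,3-dicarboxylate F6. Heating F6 with F5 (2.3 equiv) should give the bis-ester with inversion at both C6 centres, and the route is rejoined at 28.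

**Further compounds**

F1 | step 10 | tert-butyl N-methyl-N-{(2R)-2-[(1R)-3-methyl-4-oxocyclopent-2-en-1-yl]propyl}glycinate | O=C1C[C@@H]([C@@H](C)CN(C)CC(=O)OC(C)(C)C)C=C1C
F2 | step 10 | N-methyl-N-{(2R)-2-[(1R)-3-methyl-4-oxocyclopent-2-en-1-yl]propyl}glycine | O=C1C[C@@H]([C@@H](C)CN(C)CC(=O)O)C=C1C
F3 | step 14 | methyl (1R,2R,3S)-2-[4-(benzyloxy)phenyl]-3-{[2-(methylsulfanyl)phenyl]carbamoyl}cyclobutane-1-carboxylate | C1[C@@H](C(=O)OC)[C@H](c2ccc(OCc3ccccc3)cc2)[C@H]1C(=O)Nc1ccccc1SC
F4 | step 14 | methyl (1S,2R,3R,4R)-2-[4-(benzyloxy)-3-methoxyphenyl]-4-[4-(benzyloxy)phenyl]-3-{[2-(methylsulfanyl)phenyl]carbamoyl}cyclobutane-1-carboxylate | COc1cc([C@H]2[C@@H](C(=O)OC)[C@H](c3ccc(OCc4ccccc4)cc3)[C@H]2C(=O)Nc2ccccc2SC)ccc1OCc1ccccc1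
F5 | step 18 | (4R,4aS,6S,7S,7aR)-2,4,7-trimethyloctahydro-1H-cyclopenta[c]pyridin-6-yl methanesulfonate | CS(=O)(=O)O[C@H]1C[C@@H]2[C@@H](CN(C)C[C@@H]2C)[C@@H]1C
F6 | step 18 | dicaesium (1R,3R)-2-[4-(benzyloxy)-3-methoxyphenyl]-4-[4-(benzyloxy)phenyl]cyclobutane-1,3-dicarboxylate | COc1cc([C@H]2[C@H](C(=O)[O-])[C@H](c3ccc(OCc4ccccc4)cc3)[C@H]2C(=O)[O-])ccc1OCc1ccccc1.[Cs+].[Cs+]
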